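Ring numbering: C1 is the quaternary carbon, C2 the methyl-bearing alkene carbon, C3 to C5 follow, C6 is the CH(CH3) carbon and C1' the first side-chain carbon. The plan rests on cutting the cyclohexene at C1–C6, its most crowded bond, and at C3–C4. C1 carries three carbon substituents, CH3, C2 and C1', which correspond one by one to the alpha-methyl, ketone and ester carbons of ethyl 2-methylacetoacetate; C4 to C6 plus the C6 methyl are crotonaldehyde. One catalytic asymmetric Michael–aldol condensation of these two commercial compounds forms both bonds, closes the only ring and sets both stereocentres. Triflate methylation, ester-to-vinyl conversion, B-alkyl Suzuki coupling, bromination and sulfinate alkylation finish the molecule.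

Key step: step 1

Assumption: the sense of induction of the catalyst cannot be predicted with certainty for this acyclic donor. The configuration of the annulation product is to be checked, and this settles the choice between the quinidine- and quinine-derived pseudoenantiomers.

Remark on configuration: the ester carbon of the annulation product sits where C1' sits in the target. The two ring methyl groups are cis and the ester (later the chain) is trans to the C6 methyl. The ring stereocentres keep the same CIP descriptors (S at the quaternary carbon, R at the methine) from the annulation product to the target.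

Step 1
Reactants: 1 ethyl 2-methyl-3-oxobutanoate; 2 (E)-but-2-enal
Product: 4 ethyl (1S,6R)-1,6-dimethyl-2-oxocyclohex-3-ene-1-carboxylate, via Michael adduct 3 (not isolated)
Conditions: 9-O-(phenanthren-9-yl)cupreidine or -cupreine (6'-O-demethylquinidine or 6'-O-demethylquinine 9-phenanthryl ether, 10 mol %, whichever series gives 4), toluene, −20 °C; then p-TsOH·H2O (30 mol %), 4 Å MS, 80 °C
Reagents that add atoms: none
Why: The quinuclidine nitrogen removes the acidic C–H of 1 and holds the resulting Z-configured enolate as a hydrogen-bonded ion pair, while the 6'-OH of the same catalyst binds the carbonyl oxygen of s-trans 2, so that 1,4-addition forges C1–C6 and gives 3; the acid added afterwards quenches the base, enolises the acetyl group and lets its CH3 carbon (C3) attack the aldehyde carbon (C4), and loss of water leaves the C3=C4 enone. The closest known chemistry is the cinchona-alkaloid-catalysed Michael addition of alpha-substituted beta-keto esters to beta-substituted enals, which builds vicinal quaternary and tertiary centres, joined to the acid-promoted Michael–aldol condensation of acetoacetates and enals to cyclohexenones (a Robinson-type annulation). The only ring closes in the favoured 6-(enolendo)-exo-trig mode. C1 is fixed by the enolate face that the catalyst leaves open (ester and acetyl oxygens are differentiated in the ion pair) and C6 by the face of the E-enal turned towards it, the combination placing the ester trans to the C6 methyl group. The step needs 1,4- rather than 1,2-attack, one of two diastereomers and one aldol pairing: the soft stabilised enolate secures the first, the catalyst pocket has to secure the second and is the real risk, and the substrate secures the third because C1 bears no hydrogen, so the ketone can enolise only towards its CH3 group, and the reverse pairing would give a four-membered ring. After closure the stereocentres are safe, since C1 has four carbon substituents and C6 lies outside the enolisable positions of 4, and the ethyl ester (unlike a tert-butyl ester) withstands the acid so that C1 is not lost by decarboxylation.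

Step 2
Reactants: 4 ethyl (1S,6R)-1,6-dimethyl-2-oxocyclohex-3-ene-1-carboxylate
Product: 6 ethyl (1S,6R)-1,6-dimethyl-2-(trifluoromethylsulfonyloxy)cyclohex-2-ene-1-carboxylate, via lithium enolate 5 (not isolated)
Conditions: LiBH(sBu)3 (1.05 equiv), THF, −78 °C; then PhNTf2 (1.2 equiv), −78 °C to rt
Reagents that add atoms: N-phenylbis(trifluoromethanesulfonimide) (PhNTf2), O=S(=O)(N(c1ccccc1)S(=O)(=O)C(F)(F)F)C(F)(F)F
Why: Conjugate reduction–enolate trapping, in which the bulky borohydride delivers hydride to the unhindered C4 rather than to the C2 carbonyl screened by quaternary C1, and the regiodefined C2=C3 enolate 5 is O-sulfonylated by PhNTf2 without touching a stereocentre.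

Step 3
Reactants: 6 ethyl (1S,6R)-1,6-dimethyl-2-(trifluoromethylsulfonyloxy)cyclohex-2-ene-1-carboxylate
Product: 7 ethyl (1S,6R)-1,2,6-trimethylcyclohex-2-ene-1-carboxylate
Conditions: MeMgBr (1.5 equiv), Fe(acac)3 (5 mol %), THF/NMP, −30 °C to 0 °C
Reagents that add atoms: methylmagnesium bromide, C[Mg]Br
Why: Iron-catalysed Kumada-type cross-coupling of an alkenyl triflate with MeMgBr is far faster at low temperature than Grignard attack on the hindered ester, and it installs the C2 methyl group with the C2=C3 alkene already in place.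

Step 4
Reactants: 7 ethyl (1S,6R)-1,2,6-trimethylcyclohex-2-ene-1-carboxylate
Product: 8 [(1S,6R)-1,2,6-trimethylcyclohex-2-en-1-yl]methanol
Conditions: LiAlH4 (1.5 equiv), Et2O, 0 °C to reflux; aqueous work-up
Reagents that add atoms: none
Why: Standard LiAlH4 reduction of an ester to the primary alcohol, to which the isolated trisubstituted alkene and both stereocentres are inert.

Step 5
Reactants: 8 [(1S,6R)-1,2,6-trimethylcyclohex-2-en-1-yl]methanol
Product: 9 (1S,6R)-1,2,6-trimethylcyclohex-2-ene-1-carbaldehyde
Conditions: Dess–Martin periodinane (1.2 equiv), CH2Cl2, 0 °C to rt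
Reagents that add atoms: none
Why: Dess–Martin oxidation stops at the aldehyde, which has no alpha hydrogen and therefore can neither epimerise nor move its alkene into conjugation.

Step 6
Reactants: 9 (1S,6R)-1,2,6-trimethylcyclohex-2-ene-1-carbaldehyde
Product: 10 (5R,6S)-6-ethenyl-1,5,6-trimethylcyclohex-1-ene
Conditions: Ph3PCH3Br (1.5 equiv), KOtBu (1.4 equiv), THF, 0 °C to rt; volatile product kept as a pentane/THF solution
Reagents that add atoms: methyltriphenylphosphonium bromide, C[P+](c1ccccc1)(c1ccccc1)c1ccccc1.[Br-]
Why: Wittig methylenation with the small unstabilised ylide copes with alpha-quaternary aldehydes, and 9 cannot enolise under the basic conditions.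

Step 7
Reactants: 11 geranyl acetate, (2E)-3,7-dimethylocta-2,6-dien-1-yl acetate
Product: 12 (2E)-5-(3,3-dimethyloxiran-2-yl)-3-methylpent-2-en-1-yl acetate (racemic at the oxirane carbon)
Conditions: mCPBA (1.0 equiv), CH2Cl2, 0 °C
Reagents that add atoms: 3-chloroperoxybenzoic acid, OOC(=O)c1cccc(Cl)c1
Why: Prilezhaev epoxidation picks the electron-rich 6,7-alkene because the 2,3-alkene is deactivated by the allylic acetate, and the racemic new stereocentre is destroyed in the next step.

Step 8
Reactants: 12 (2E)-5-(3,3-dimethyloxiran-2-yl)-3-methylpent-2-en-1-yl acetate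
Product: 13 (2E)-3-methyl-6-oxohex-2-en-1-yl acetate
Conditions: H5IO6 (1.1 equiv), THF/H2O, 0 °C
Reagents that add atoms: none
Why: Periodic acid opens the epoxide to the glycol and cleaves it (Malaprade-type cleavage) to the aldehyde and acetone without touching the allylic acetate or the E alkene.

Step 9
Reactants: 13 (2E)-3-methyl-6-oxohex-2-en-1-yl acetate
Product: 14 (2E)-3-methylhept-2-en-6-yn-1-ol
Conditions: dimethyl (1-diazo-2-oxopropyl)phosphonate (1.3 equiv), K2CO3 (3 equiv), MeOH, 0 °C to rt
Reagents that add atoms: dimethyl (1-diazo-2-oxopropyl)phosphonate (Ohira–Bestmann reagent), COP(=O)(OC)C(=[N+]=[N-])C(C)=O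
Why: Ohira–Bestmann (Seyferth–Gilbert) homologation turns the aldehyde into the terminal alkyne, and the same K2CO3/MeOH medium transesterifies the acetate, so the protecting group leaves without a step of its own.

Step 10
Reactants: 14 (2E)-3-methylhept-2-en-6-yn-1-ol
Product: 16 (2E)-3-methyloct-2-en-6-yn-1-ol, via dilithio dianion 15 (not isolated)
Conditions: n-BuLi (2.1 equiv), THF, −78 °C to 0 °C; then MeI (1.1 equiv), −78 °C to rt
Reagents that add atoms: iodomethane, CI
Why: Alkylation of an alkynol dianion, in which the lithium acetylide carbon is methylated in THF without polar cosolvent while the aggregated lithium alkoxide stays unreactive towards the single equivalent of MeI.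

Step 11
Reactants: 16 (2E)-3-methyloct-2-en-6-yn-1-ol
Product: 18 (2E,6E)-7-iodo-3-methylocta-2,6-dien-1-ol, via alkenylzirconocene 17 (not isolated)
Conditions: Cp2ZrHCl (3 equiv), THF, 50 °C, dark; then I2, THF, 0 °C
Reagents that add atoms: iodine, II
Why: Hydrozirconation–iodinolysis, in which one equivalent of Cp2ZrHCl is consumed by the OH group, syn addition of Zr–H to the alkyne under equilibrating conditions (excess reagent, warming) places zirconium on the less hindered methyl-bearing carbon, and I2 cleaves the C–Zr bond with retention to give the 6E iodide, any regioisomer being removed by chromatography.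

Step 12
Reactants: 10 (5R,6S)-6-ethenyl-1,5,6-trimethylcyclohex-1-ene; 18 (2E,6E)-7-iodo-3-methylocta-2,6-dien-1-ol
Product: 20 (2E,6E)-3,7-dimethyl-9-[(1S,6R)-1,2,6-trimethylcyclohex-2-en-1-yl]nona-2,6-dien-1-ol, via B-alkyl borane 19 (not isolated)
Conditions: 10, 9-BBN (1.2 equiv), THF, 0 °C to rt; then H2O, Cs2CO3 (2 equiv), 18, Pd(dppf)Cl2 (5 mol %), AsPh3 (10 mol %), DMF, rt to 50 °C
Reagents that add atoms: none
Why: 9-BBN adds only to the monosubstituted alkene of 10 with boron on the terminal carbon, and the B-alkyl Suzuki–Miyaura coupling of 19 with alkenyl iodide 18 proceeds with retention of the E geometry while the free allylic alcohol and the trisubstituted alkenes stay untouched.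

Step 13
Reactants: 20 (2E,6E)-3,7-dimethyl-9-[(1S,6R)-1,2,6-trimethylcyclohex-2-en-1-yl]nona-2,6-dien-1-ol
Product: 21 (5R,6S)-6-[(3E,7E)-9-bromo-3,7-dimethylnona-3,7-dien-1-yl]-1,5,6-trimethylcyclohex-1-ene
Conditions: CBr4 (1.2 equiv), PPh3 (1.25 equiv), CH2Cl2, −20 °C to 0 °C; used without storage
Reagents that add atoms: carbon tetrabromide, BrC(Br)(Br)Br
Why: The Appel bromination works under neutral conditions and replaces the primary allylic oxyphosphonium group by SN2 attack of bromide, without allylic transposition or loss of alkene geometry.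

Step 14
Reactants: 22 hypotaurine (2-aminoethanesulfinic acid)
Product: 23 2-guanidinoethanesulfinic acid (zwitterion: guanidinium sulfinate)
Conditions: 1H-pyrazole-1-carboxamidine hydrochloride (1.0 equiv), NaOH (1.0 equiv), H2O, rt, argon; precipitation with EtOH
Reagents that add atoms: 1H-pyrazole-1-carboxamidine hydrochloride, Cl.N=C(N)n1cccn1
Why: Guanylation of a primary amine by amidine transfer from pyrazole-1-carboxamidine, which leaves the sulfinate untouched and gives a zwitterion that should precipitate.

Step 15
Reactants: 21 (5R,6S)-6-[(3E,7E)-9-bromo-3,7-dimethylnona-3,7-dien-1-yl]-1,5,6-trimethylcyclohex-1-ene; 23 2-guanidinoethanesulfinic acid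
Product: 25 agelasidine C, 2-(2-{[(2E,6E)-3,7-dimethyl-9-[(1S,6R)-1,2,6-trimethylcyclohex-2-en-1-yl]nona-2,6-dien-1-yl]sulfonyl}ethyl)guanidine, via hydrobromide salt 24 (not isolated)
Conditions: DMF/H2O, 0 °C to rt, argon; then 1 M NaOH (1.0 equiv), 0 °C, extraction with CHCl3/i-PrOH
Reagents that add atoms: none
Why: S-alkylation of a sulfinate by a primary allylic bromide (SN2) gives the sulfone, the guanidine of zwitterion 23 being protonated and hence not nucleophilic so that no protecting group is needed, and a brief cold treatment with one equivalent of NaOH frees the base.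

Compound list
1 | ethyl 2-methyl-3-oxobutanoate (racemic, configurationally labile) | CCOC(=O)C(C)C(C)=O | starting material
2 | (E)-but-2-enal | C/C=C/C=O | starting material
3 | ethyl (2S,3R)-2-acetyl-2,3-dimethyl-5-oxopentanoate | O=CC[C@@H](C)[C@](C(C)=O)(C)C(=O)OCC | intermediate
4 | ethyl (1S,6R)-1,6-dimethyl-2-oxocyclohex-3-ene-1-carboxylate | O=C1C=CC[C@@H](C)[C@]1(C)C(=O)OCC | intermediate
5 | lithium (5R,6S)-6-(ethoxycarbonyl)-5,6-dimethylcyclohex-1-en-1-olate | [Li+].[O-]C1=CCC[C@@H](C)[C@]1(C)C(=O)OCC | intermediate
6 | ethyl (1S,6R)-1,6-dimethyl-2-(trifluoromethylsulfonyloxy)cyclohex-2-ene-1-carboxylate | O=S(=O)(OC1=CCC[C@@H](C)[C@]1(C)C(=O)OCC)C(F)(F)F | intermediate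
7 | ethyl (1S,6R)-1,2,6-trimethylcyclohex-2-ene-1-carboxylate | CC1=CCC[C@@H](C)[C@]1(C)C(=O)OCC | intermediate
8 | [(1S,6R)-1,2,6-trimethylcyclohex-2-en-1-yl]methanol | CC1=CCC[C@@H](C)[C@]1(C)CO | intermediate
9 | (1S,6R)-1,2,6-trimethylcyclohex-2-ene-1-carbaldehyde | CC1=CCC[C@@H](C)[C@]1(C)C=O | intermediate
10 | (5R,6S)-6-ethenyl-1,5,6-trimethylcyclohex-1-ene | CC1=CCC[C@@H](C)[C@]1(C)C=C | intermediate
11 | geranyl acetate | CC(C)=CCC/C(C)=C/COC(C)=O | starting material
12 | (2E)-5-(3,3-dimethyloxiran-2-yl)-3-methylpent-2-en-1-yl acetate (racemic) | CC1(C)OC1CC/C(C)=C/COC(C)=O | intermediate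
13 | (2E)-3-methyl-6-oxohex-2-en-1-yl acetate | O=CCC/C(C)=C/COC(C)=O | intermediate
14 | (2E)-3-methylhept-2-en-6-yn-1-ol | C#CCC/C(C)=C/CO | intermediate
15 | dilithium salt (alkoxide and acetylide) of 14 | [Li]C#CCC/C(C)=C/CO[Li] | intermediate
16 | (2E)-3-methyloct-2-en-6-yn-1-ol | CC#CCC/C(C)=C/CO | intermediate
17 | (2E,6E)-7-[chlorobis(cyclopentadienyl)zirconio]-3-methylocta-2,6-dien-1-yl oxide bound to Cp2ZrCl | Cl[Zr](C1C=CC=C1)(C1C=CC=C1)/C(C)=C/CC/C(C)=C/CO[Zr](Cl)(C1C=CC=C1)C1C=CC=C1 | intermediate
18 | (2E,6E)-7-iodo-3-methylocta-2,6-dien-1-ol | I/C(C)=C/CC/C(C)=C/CO | intermediate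
19 | 9-{2-[(1S,6R)-1,2,6-trimethylcyclohex-2-en-1-yl]ethyl}-9-borabicyclo[3.3.1]nonane | CC1=CCC[C@@H](C)[C@]1(C)CCB1C2CCCC1CCC2 | intermediate
20 | (2E,6E)-3,7-dimethyl-9-[(1S,6R)-1,2,6-trimethylcyclohex-2-en-1-yl]nona-2,6-dien-1-ol | CC1=CCC[C@@H](C)[C@]1(C)CC/C(C)=C/CC/C(C)=C/CO | intermediate
21 | (5R,6S)-6-[(3E,7E)-9-bromo-3,7-dimethylnona-3,7-dien-1-yl]-1,5,6-trimethylcyclohex-1-ene | CC1=CCC[C@@H](C)[C@]1(C)CC/C(C)=C/CC/C(C)=C/CBr | intermediate
22 | hypotaurine | NCCS(=O)O | starting material
23 | 2-guanidinoethanesulfinic acid (exists as zwitterion) | NC(N)=NCCS(=O)O | intermediate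
24 | agelasidine C hydrobromide | CC1=CCC[C@@H](C)[C@]1(C)CC/C(C)=C/CC/C(C)=C/CS(=O)(=O)CCNC(N)=[NH2+].[Br-] | intermediate
25 | agelasidine C | CC1=CCC[C@@H](C)[C@]1(C)CC/C(C)=C/CC/C(C)=C/CS(=O)(=O)CCN=C(N)N | target

Total step count: 15. Longest linear sequence: 9 (steps 1 to 6, 12, 13, 15).

Steps most likely to fail

Step 1. The acyclic enolate is conformationally free and only weakly acidic. Face discrimination at C1 may therefore be poor, and an uncatalysed background addition to the beta-substituted enal may erode both selectivities. The fallback sets out from 1 and 2 and comes back at 4, and it activates the enal covalently instead of by hydrogen bonding. (S)-2-[Diphenyl(trimethylsilyloxy)methyl]pyrrolidine (10 mol %) and benzoic acid in toluene turn 2 into its E-iminium ion. One face of this ion is blocked by the diarylmethyl group, so C6 should be set as R whatever the donor does. C1 is then left to the substrate, and 3 is expected along with its C2 epimer, ethyl (2R,3R)-2-acetyl-2,3-dimethyl-5-oxopentanoate F1. The same p-TsOH closure would give 4 and ethyl (1R,6R)-1,6-dimethyl-2-oxocyclohex-3-ene-1-carboxylate F2. These are diastereomers and are separated by chromatography, so material is lost but enantiopurity is secured.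

Step 12. Transmetalation from the bulky borane to palladium may be slow, which would let protodeboronation and reduction of the iodide take over. The fallback sets out from 10 and 18 and comes back at 20, and it replaces boron by zinc.
- Borane 19, made as before from 10, is oxidised with NaOH/H2O2 to 2-[(1S,6R)-1,2,6-trimethylcyclohex-2-en-1-yl]ethan-1-ol F3.
- I2, PPh3 and imidazole convert it into (5R,6S)-6-(2-iodoethyl)-1,5,6-trimethylcyclohex-1-ene F4.
- Direct insertion of Zn dust in the presence of LiCl in THF gives {2-[(1S,6R)-1,2,6-trimethylcyclohex-2-en-1-yl]ethyl}zinc iodide F5.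
- Iodide 18 is silylated (TBSCl, imidazole) to tert-butyl{[(2E,6E)-7-iodo-3-methylocta-2,6-dien-1-yl]oxy}dimethylsilane F6.
- Negishi coupling of F5 with F6 under Pd(dppf)Cl2 in THF should give the tert-butyldimethylsilyl ether of 20 F7.
- TBAF in THF releases 20 from F7.

Step 15. The lipophilic bromide and the salt-like sulfinate may not meet in one phase. Hydrolysis of the bromide, or O-alkylation followed by rearrangement, could then compete, and the polar product is hard to purify. The fallback sets out from 21 and 22 and comes back at 25, and it masks the guanidine to make both partners and the product lipophilic.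
- Hypotaurine 22 is treated with N,N'-di-Boc-1H-pyrazole-1-carboxamidine and NaOH (1 equiv) in MeOH to give sodium 2-{[bis(tert-butoxycarbonylamino)methylidene]amino}ethanesulfinate F8.
- F8 is alkylated with 21 in dry DMF to N,N'-bis(tert-butoxycarbonyl)agelasidine C F9, which can be purified on silica.
- The carbamates are removed without protic acid, which could cyclise the polyene. TMSOTf/2,6-lutidine in CH2Cl2 at 0 °C followed by MeOH gives agelasidine C trifluoromethanesulfonate F10.
- Cold 1 M NaOH (1 equiv) converts F10 into 25.

Further compounds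
F1 | step 1 | ethyl (2R,3R)-2-acetyl-2,3-dimethyl-5-oxopentanoate | O=CC[C@@H](C)[C@@](C(C)=O)(C)C(=O)OCC
F2 | step 1 | ethyl (1R,6R)-1,6-dimethyl-2-oxocyclohex-3-ene-1-carboxylate | O=C1C=CC[C@@H](C)[C@@]1(C)C(=O)OCC
F3 | step 12 | 2-[(1S,6R)-1,2,6-trimethylcyclohex-2-en-1-yl]ethan-1-ol | CC1=CCC[C@@H](C)[C@]1(C)CCO
F4 | step 12 | (5R,6S)-6-(2-iodoethyl)-1,5,6-trimethylcyclohex-1-ene | CC1=CCC[C@@H](C)[C@]1(C)CCI
F5 | step 12 | {2-[(1S,6R)-1,2,6-trimethylcyclohex-2-en-1-yl]ethyl}zinc iodide | CC1=CCC[C@@H](C)[C@]1(C)CC[Zn]I
F6 | step 12 | tert-butyl{[(2E,6E)-7-iodo-3-methylocta-2,6-dien-1-yl]oxy}dimethylsilane | I/C(C)=C/CC/C(C)=C/CO[Si](C)(C)C(C)(C)C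
F7 | step 12 | tert-butyldimethylsilyl ether of 20 | CC1=CCC[C@@H](C)[C@]1(C)CC/C(C)=C/CC/C(C)=C/CO[Si](C)(C)C(C)(C)C
F8 | step 15 | sodium 2-{[bis(tert-butoxycarbonylamino)methylidene]amino}ethanesulfinate | CC(C)(C)OC(=O)NC(=NCCS(=O)[O-])NC(=O)OC(C)(C)C.[Na+]
F9 | step 15 | N,N'-bis(tert-butoxycarbonyl)agelasidine C | CC1=CCC[C@@H](C)[C@]1(C)CC/C(C)=C/CC/C(C)=C/CS(=O)(=O)CCN=C(NC(=O)OC(C)(C)C)NC(=O)OC(C)(C)C
F10 | step 15 | agelasidine C trifluoromethanesulfonate | CC1=CCC[C@@H](C)[C@]1(C)CC/C(C)=C/CC/C(C)=C/CS(=O)(=O)CCNC(N)=[NH2+].[O-]S(=O)(=O)C(F)(F)F
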